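**Plan**

1. Retrosynthesis cuts (a) the bond from the indane methine to the benzodioxane arene, (b) in the benzodioxane half the ring CH2–O(aryl) bond, and (c) in the indane half the exocyclic C=C(CH3)2 bond and the aryl–CHO bond.
2. Enabling feature: C2 of the 1,4-dioxane ring carries the aryl ether oxygen and two one-carbon arms (ring C3H2–O and the carbinol carbon), a hidden 2-aryloxypropane-1,3-diol. Tying both arms into an oxetane gives an achiral catechol mono(oxetan-3-yl) ether whose free ortho OH can attack either oxetane CH2 in a 6-exo closure.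
3. Forward, benzodioxane half: oxetanyl ether, Baeyer–Villiger to the phenol, acid-catalysed oxetane opening that closes the dioxane ring and leaves CH2OH, then CH2OH → CO2Me → C(CH3)2OH and borylation of the aryl bromide.
4. Forward, indane half: 6-hydroxyindan-1-one gains the isopropylidene group (aldol addition, dehydration), the C1 oxygen (Luche) and the C7 formyl group (ortho-lithiation). The halves are then joined at C1 and the MOM group is removed.
5. Stereochemistry: dioxane C2 comes from a chiral phosphoric acid choosing between two enantiotopic CH2 groups. Indane C1 comes from a chiral palladium catalyst in an enantioconvergent allyl–aryl coupling. The alkene bears two identical methyls and has no geometry.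

Key step: step 3

Remark: indane positions are numbered with the aryl-bearing carbon as C1 (formyl at C7, oxygen at C6). The sense of induction of the two chiral catalysts (steps 3 and 14) cannot be predicted with certainty, so in each case the catalyst enantiomer that delivers the stated configuration is the one meant.

**Step 1**
Reactants: 1 3-bromo-2-hydroxy-5-methylbenzaldehyde; 2 oxetan-3-yl 4-methylbenzenesulfonate
Product: 3 3-bromo-5-methyl-2-(oxetan-3-yloxy)benzaldehyde
Conditions: Cs2CO3, DMF, 90 °C
Reagents that add atoms: none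
Why: Williamson etherification, in which the caesium phenoxide of 1 displaces tosylate at C3 of the oxetane by SN2; no stereocentre forms.

**Step 2**
Reactants: 3 3-bromo-5-methyl-2-(oxetan-3-yloxy)benzaldehyde
Product: 5 3-bromo-5-methyl-2-(oxetan-3-yloxy)phenol, via aryl formate 4 (not isolated)
Conditions: mCPBA, CH2Cl2, 0 °C → rt; aq. NaHCO3 wash; then K2CO3 (cat.), MeOH, 0 °C; neutral work-up
Reagents that add atoms: mCPBA, O=C(OO)c1cccc(Cl)c1
Why: Baeyer–Villiger oxidation in which the electron-rich 2-alkoxyaryl group migrates gives the aryl formate, and mild methanolysis frees the phenol while the oxetane, inert to carboxylic acid and carbonate at these temperatures, stays closed.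

**Step 3**
Reactants: 5 3-bromo-5-methyl-2-(oxetan-3-yloxy)phenol
Product: 6 [(2R)-8-bromo-6-methyl-2,3-dihydro-1,4-benzodioxin-2-yl]methanol
Conditions: STRIP [SPINOL-derived phosphoric acid with 2,4,6-triisopropylphenyl groups at C6 and C6'] (5 mol %), PhMe, 25 °C
Reagents that add atoms: none
Why: The chiral phosphoric acid should act bifunctionally, its P–OH hydrogen-bonding to the oxetane oxygen while its P=O oxygen accepts a hydrogen bond from the phenol O–H, so that the phenol oxygen displaces the activated oxetane oxygen at one of the two enantiotopic CH2 carbons in an SN2 opening driven by release of the oxetane ring strain. The closest known reaction type is the chiral-phosphoric-acid-catalysed intramolecular desymmetrisation of oxetan-3-yl ethers by a tethered O–H nucleophile to give 1,4-dioxanes. The dioxane ring closes in the 6-exo-tet mode (phenol O, two arene carbons, ether O, oxetane C3 and the attacked CH2, with the breaking C–O bond outside the new ring). The new stereocentre is the former oxetane C3; no bond to it is made or broken, and its configuration is fixed only by which enantiotopic CH2 the catalyst presents to the phenol, so it is catalyst-controlled. The step needs enantiotopic-group selection and the absence of an uncatalysed or intermolecular background; the ortho placement of OH and oxetanyl ether on the arene allows only the six-membered closure, and acid-free 5 in dilute non-polar solvent should keep the opening inside the hydrogen-bonded complex.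

**Step 4**
Reactants: 6 [(2R)-8-bromo-6-methyl-2,3-dihydro-1,4-benzodioxin-2-yl]methanol
Product: 7 (2S)-8-bromo-6-methyl-2,3-dihydro-1,4-benzodioxine-2-carboxylic acid
Conditions: TEMPO (20 mol %), PhI(OAc)2 (2.2 equiv), MeCN/H2O, rt
Reagents that add atoms: water, O
Why: Oxoammonium oxidation of the primary alcohol through the aldehyde hydrate to the acid runs under near-neutral conditions, so the α-aryloxy stereocentre and the aryl bromide should be untouched (the descriptor changes from R to S only because the priorities change).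

**Step 5**
Reactants: 7 (2S)-8-bromo-6-methyl-2,3-dihydro-1,4-benzodioxine-2-carboxylic acid
Product: 8 methyl (2S)-8-bromo-6-methyl-2,3-dihydro-1,4-benzodioxine-2-carboxylate
Conditions: TMSCHN2, PhMe/MeOH, 0 °C
Reagents that add atoms: (trimethylsilyl)diazomethane, C[Si](C)(C)C=[N+]=[N-]
Why: Esterification with the diazoalkane is base-free, so the C2–H next to the carboxyl group, whose removal would open the ring by β-elimination of aryloxide, is never deprotonated.

**Step 6**
Reactants: 8 methyl (2S)-8-bromo-6-methyl-2,3-dihydro-1,4-benzodioxine-2-carboxylate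
Product: 9 2-[(2S)-8-bromo-6-methyl-2,3-dihydro-1,4-benzodioxin-2-yl]propan-2-ol
Conditions: MeMgBr (3 equiv), THF, −78 → 0 °C; aq. NH4Cl
Reagents that add atoms: methylmagnesium bromide, C[Mg]Br
Why: Double Grignard addition to the ester gives the tertiary alcohol; at low temperature carbonyl addition should outrun α-deprotonation so that C2 keeps its configuration, and MeMgBr does not exchange with the aryl bromide.

**Step 7**
Reactants: 9 2-[(2S)-8-bromo-6-methyl-2,3-dihydro-1,4-benzodioxin-2-yl]propan-2-ol
Product: 10 2-[(2S)-6-methyl-8-(4,4,5,5-tetramethyl-1,3,2-dioxaborolan-2-yl)-2,3-dihydro-1,4-benzodioxin-2-yl]propan-2-ol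
Conditions: B2pin2, PdCl2(dppf) (3 mol %), KOAc, 1,4-dioxane, 90 °C
Reagents that add atoms: bis(pinacolato)diboron, CC1(C)OB(OC1(C)C)B1OC(C)(C)C(C)(C)O1
Why: Miyaura borylation of the aryl bromide tolerates the free tertiary alcohol and the aryl alkyl ethers.

**Step 8**
Reactants: 11 6-hydroxy-2,3-dihydro-1H-inden-1-one
Product: 12 6-(methoxymethoxy)-2,3-dihydro-1H-inden-1-one
Conditions: MOMCl, K2CO3, acetone, rt
Reagents that add atoms: chloromethyl methyl ether, COCCl
Why: O-alkylation of the phenoxide gives the MOM ether, which later directs ortho-lithiation and comes off under mild acid.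

**Step 9**
Reactants: 12 6-(methoxymethoxy)-2,3-dihydro-1H-inden-1-one
Product: 13 rac-2-(2-hydroxypropan-2-yl)-6-(methoxymethoxy)-2,3-dihydro-1H-inden-1-one
Conditions: LDA, THF, −78 °C; acetone; AcOH quench at −78 °C
Reagents that add atoms: acetone, CC(C)=O
Why: Directed aldol addition of the lithium enolate (only C2 can be deprotonated) to acetone, quenched cold to prevent retro-aldol; the C2 stereocentre is removed in the next step.

**Step 10**
Reactants: 13 rac-2-(2-hydroxypropan-2-yl)-6-(methoxymethoxy)-2,3-dihydro-1H-inden-1-one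
Product: 14 6-(methoxymethoxy)-2-(propan-2-ylidene)-2,3-dihydro-1H-inden-1-one
Conditions: Burgess reagent, PhMe, 60 °C; then DBU (cat.), rt
Reagents that add atoms: none
Why: Burgess dehydration of the tertiary β-hydroxy ketone removes the acidic C2–H, and DBU should bring any deconjugated isopropenyl isomer into conjugation, so the exocyclic tetrasubstituted enone forms regiospecifically.

**Step 11**
Reactants: 14 6-(methoxymethoxy)-2-(propan-2-ylidene)-2,3-dihydro-1H-inden-1-one
Product: 15 rac-6-(methoxymethoxy)-2-(propan-2-ylidene)-2,3-dihydro-1H-inden-1-ol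
Conditions: NaBH4, CeCl3·7H2O, MeOH, 0 °C
Reagents that add atoms: none
Why: Luche 1,2-reduction of the cross-conjugated aryl enone gives the racemic allylic alcohol and leaves the alkene alone.

**Step 12**
Reactants: 15 rac-6-(methoxymethoxy)-2-(propan-2-ylidene)-2,3-dihydro-1H-inden-1-ol
Product: 16 rac-3-hydroxy-5-(methoxymethoxy)-2-(propan-2-ylidene)-2,3-dihydro-1H-indene-4-carbaldehyde
Conditions: s-BuLi (2.3 equiv), TMEDA, THF, −78 → −40 °C; DMF; aq. NH4Cl
Reagents that add atoms: N,N-dimethylformamide, CN(C)C=O
Why: Directed ortho-metalation, in which the lithium alkoxide at C1 and the MOM ether flank C7 and together should steer the base to that position, followed by formylation of the aryllithium with DMF.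

**Step 13**
Reactants: 16 rac-3-hydroxy-5-(methoxymethoxy)-2-(propan-2-ylidene)-2,3-dihydro-1H-indene-4-carbaldehyde
Product: 17 rac-tert-butyl [7-formyl-6-(methoxymethoxy)-2-(propan-2-ylidene)-2,3-dihydro-1H-inden-1-yl] carbonate
Conditions: Boc2O, DMAP (10 mol %), MeCN, rt
Reagents that add atoms: di-tert-butyl dicarbonate, CC(C)(C)OC(=O)OC(=O)OC(C)(C)C
Why: DMAP-catalysed acylation of the secondary alcohol gives the mixed carbonate, a leaving group that releases its own base on ionisation.

**Step 14**
Reactants: 17 rac-tert-butyl [7-formyl-6-(methoxymethoxy)-2-(propan-2-ylidene)-2,3-dihydro-1H-inden-1-yl] carbonate; 10 2-[(2S)-6-methyl-8-(4,4,5,5-tetramethyl-1,3,2-dioxaborolan-2-yl)-2,3-dihydro-1,4-benzodioxin-2-yl]propan-2-ol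
Product: 18 (3S)-3-[(3S)-3-(2-hydroxypropan-2-yl)-7-methyl-2,3-dihydro-1,4-benzodioxin-5-yl]-5-(methoxymethoxy)-2-(propan-2-ylidene)-2,3-dihydro-1H-indene-4-carbaldehyde
Conditions: Pd2(dba)3 (2.5 mol %), SEGPHOS (6 mol %), THF/H2O (10:1), 40 °C
Reagents that add atoms: none
Why: Proposed new method: zerovalent palladium should ionise the allylic carbonate to a π-allyl complex spanning C1–C2–C(CH3)2; because the outer terminus carries two identical methyl groups, η3–η1–η3 slippage through it exchanges the two allyl faces, so both enantiomers of 17 feed the one (allyl)(aryl)palladium diastereomer favoured by the chiral bisphosphine after transmetalation with boronate 10 (activated by the tert-butoxide/hydroxide released on ionisation), and C–C reductive elimination should occur at C1 because coupling at the C(CH3)2 terminus would build a quaternary carbon, which keeps the tetrasubstituted exocyclic alkene and sets C1 under catalyst control; the closest known reaction types are the Suzuki–Miyaura coupling of allylic carbonates with arylboron reagents at the less substituted allyl terminus and the enantioconvergent rhodium- and palladium-catalysed allylic arylation of racemic cyclic allyl electrophiles.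

**Step 15**
Reactants: 18 (3S)-3-[(3S)-3-(2-hydroxypropan-2-yl)-7-methyl-2,3-dihydro-1,4-benzodioxin-5-yl]-5-(methoxymethoxy)-2-(propan-2-ylidene)-2,3-dihydro-1H-indene-4-carbaldehyde
Product: 19 Diaporindene H
Conditions: HCl (2 M aq), THF, 40 °C
Reagents that add atoms: none
Why: Acid hydrolysis of the MOM acetal, assisted by the neighbouring formyl group, should free the phenol under conditions too mild to protonate the tetrasubstituted alkene or ionise the tertiary alcohol.

**Compound list**

1 | 3-bromo-2-hydroxy-5-methylbenzaldehyde | Cc1cc(Br)c(O)c(C=O)c1 | starting material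
2 | oxetan-3-yl 4-methylbenzenesulfonate | Cc1ccc(cc1)S(=O)(=O)OC1COC1 | starting material
3 | 3-bromo-5-methyl-2-(oxetan-3-yloxy)benzaldehyde | Cc1cc(Br)c(OC2COC2)c(C=O)c1 | intermediate
4 | 3-bromo-5-methyl-2-(oxetan-3-yloxy)phenyl formate | Cc1cc(Br)c(OC2COC2)c(OC=O)c1 | intermediate (not isolated)
5 | 3-bromo-5-methyl-2-(oxetan-3-yloxy)phenol | Cc1cc(Br)c(OC2COC2)c(O)c1 | intermediate
6 | [(2R)-8-bromo-6-methyl-2,3-dihydro-1,4-benzodioxin-2-yl]methanol | Cc1cc(Br)c2O[C@H](CO)COc2c1 | intermediate
7 | (2S)-8-bromo-6-methyl-2,3-dihydro-1,4-benzodioxine-2-carboxylic acid | Cc1cc(Br)c2O[C@H](C(=O)O)COc2c1 | intermediate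
8 | methyl (2S)-8-bromo-6-methyl-2,3-dihydro-1,4-benzodioxine-2-carboxylate | Cc1cc(Br)c2O[C@H](C(=O)OC)COc2c1 | intermediate
9 | 2-[(2S)-8-bromo-6-methyl-2,3-dihydro-1,4-benzodioxin-2-yl]propan-2-ol | Cc1cc(Br)c2O[C@H](C(C)(C)O)COc2c1 | intermediate
10 | 2-[(2S)-6-methyl-8-(4,4,5,5-tetramethyl-1,3,2-dioxaborolan-2-yl)-2,3-dihydro-1,4-benzodioxin-2-yl]propan-2-ol | Cc1cc(B3OC(C)(C)C(C)(C)O3)c2O[C@H](C(C)(C)O)COc2c1 | intermediate
11 | 6-hydroxy-2,3-dihydro-1H-inden-1-one | O=C1CCc2ccc(O)cc21 | starting material
12 | 6-(methoxymethoxy)-2,3-dihydro-1H-inden-1-one | COCOc1ccc2CCC(=O)c2c1 | intermediate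
13 | rac-2-(2-hydroxypropan-2-yl)-6-(methoxymethoxy)-2,3-dihydro-1H-inden-1-one | COCOc1ccc2CC(C(C)(C)O)C(=O)c2c1 | intermediate
14 | 6-(methoxymethoxy)-2-(propan-2-ylidene)-2,3-dihydro-1H-inden-1-one | COCOc1ccc2CC(=C(C)C)C(=O)c2c1 | intermediate
15 | rac-6-(methoxymethoxy)-2-(propan-2-ylidene)-2,3-dihydro-1H-inden-1-ol | COCOc1ccc2CC(=C(C)C)C(O)c2c1 | intermediate
16 | rac-3-hydroxy-5-(methoxymethoxy)-2-(propan-2-ylidene)-2,3-dihydro-1H-indene-4-carbaldehyde | COCOc1ccc2CC(=C(C)C)C(O)c2c1C=O | intermediate
17 | rac-tert-butyl [7-formyl-6-(methoxymethoxy)-2-(propan-2-ylidene)-2,3-dihydro-1H-inden-1-yl] carbonate | COCOc1ccc2CC(=C(C)C)C(OC(=O)OC(C)(C)C)c2c1C=O | intermediate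
18 | (3S)-3-[(3S)-3-(2-hydroxypropan-2-yl)-7-methyl-2,3-dihydro-1,4-benzodioxin-5-yl]-5-(methoxymethoxy)-2-(propan-2-ylidene)-2,3-dihydro-1H-indene-4-carbaldehyde | CC(C)=C1Cc2ccc(OCOC)c(C=O)c2[C@H]1c1cc(C)cc2c1O[C@H](C(C)(C)O)CO2 | intermediate
19 | Diaporindene H, (3S)-5-hydroxy-3-[(3S)-3-(2-hydroxypropan-2-yl)-7-methyl-2,3-dihydro-1,4-benzodioxin-5-yl]-2-(propan-2-ylidene)-2,3-dihydro-1H-indene-4-carbaldehyde | CC(C)=C1Cc2ccc(O)c(C=O)c2[C@H]1c1cc(C)cc2c1O[C@H](C(C)(C)O)CO2 | target

**Step count and risks**

Total: 15 steps. Longest linear sequence: 9 steps (steps 1–7, 14, 15); the indane half takes 6 steps (8–13) before the union.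

Steps most likely to fail:

1. Step 14 (Proposed new method). The ligand may not differentiate the two allyl faces well enough at C1, ionisation of the hindered carbonate may be slow, and β-hydride loss from the allylpalladium intermediate to a diene or aryl transfer to the wrong allyl terminus may compete. Fallback (known chemistry, no catalyst control at C1): from 17 and 10, the ordinary Suzuki–Miyaura coupling of the allylic carbonate with Pd(PPh3)4 and K3PO4 in THF/water should give 18 together with its C1 epimer (3R)-3-[(3S)-3-(2-hydroxypropan-2-yl)-7-methyl-2,3-dihydro-1,4-benzodioxin-5-yl]-5-(methoxymethoxy)-2-(propan-2-ylidene)-2,3-dihydro-1H-indene-4-carbaldehyde F1. Because the dioxane centre is already fixed, the two are diastereomers and would be separated by preparative chromatography; the route is rejoined at 18.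

2. Step 3 (key step). The catalyst may discriminate poorly between the two enantiotopic oxetane CH2 groups, or an acid-promoted background opening may erode the selectivity. Fallback (resolution instead of desymmetrisation): from 5, ring opening with an achiral acid (diphenyl phosphate, PhMe) should give racemic (8-bromo-6-methyl-2,3-dihydro-1,4-benzodioxin-2-yl)methanol F2. Lipase-catalysed transesterification with vinyl acetate, with the enzyme chosen so that the unwanted (S)-alcohol is acylated to [(2R)-8-bromo-6-methyl-2,3-dihydro-1,4-benzodioxin-2-yl]methyl acetate F3, would leave the (R)-alcohol, and the route is rejoined at 6.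

3. Step 12. The base may deprotonate the benzylic and allylic C3–H2 or lithiate C5 instead of C7. Fallback (formylation before the alkene is present, with the aldehyde carried as an acetal):
   - From 12, NaBH4 reduction gives 6-(methoxymethoxy)-2,3-dihydro-1H-inden-1-ol F4.
   - Lithiation with n-BuLi/TMEDA between the alkoxide and the MOM ether, then DMF, gives 3-hydroxy-5-(methoxymethoxy)-2,3-dihydro-1H-indene-4-carbaldehyde F5.
   - HC(OMe)3 with PPTS in MeOH gives 7-(dimethoxymethyl)-6-(methoxymethoxy)-2,3-dihydro-1H-inden-1-ol F6.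
   - Dess–Martin oxidation gives 7-(dimethoxymethyl)-6-(methoxymethoxy)-2,3-dihydro-1H-inden-1-one F7.
   - Aldol addition to acetone as in step 9 gives 7-(dimethoxymethyl)-2-(2-hydroxypropan-2-yl)-6-(methoxymethoxy)-2,3-dihydro-1H-inden-1-one F8.
   - Burgess dehydration gives 7-(dimethoxymethyl)-6-(methoxymethoxy)-2-(propan-2-ylidene)-2,3-dihydro-1H-inden-1-one F9.
   - Luche reduction gives 7-(dimethoxymethyl)-6-(methoxymethoxy)-2-(propan-2-ylidene)-2,3-dihydro-1H-inden-1-ol F10.
   - PPTS in wet acetone hydrolyses the acetal, and the route is rejoined at 16.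

**Further compounds**

F1 | step 14 | (3R)-3-[(3S)-3-(2-hydroxypropan-2-yl)-7-methyl-2,3-dihydro-1,4-benzodioxin-5-yl]-5-(methoxymethoxy)-2-(propan-2-ylidene)-2,3-dihydro-1H-indene-4-carbaldehyde | CC(C)=C1Cc2ccc(OCOC)c(C=O)c2[C@@H]1c1cc(C)cc2c1O[C@H](C(C)(C)O)CO2
F2 | step 3 | rac-(8-bromo-6-methyl-2,3-dihydro-1,4-benzodioxin-2-yl)methanol | Cc1cc(Br)c2OC(CO)COc2c1
F3 | step 3 | [(2R)-8-bromo-6-methyl-2,3-dihydro-1,4-benzodioxin-2-yl]methyl acetate | Cc1cc(Br)c2O[C@@H](COC(C)=O)COc2c1
F4 | step 12 | rac-6-(methoxymethoxy)-2,3-dihydro-1H-inden-1-ol | COCOc1ccc2CCC(O)c2c1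
F5 | step 12 | rac-3-hydroxy-5-(methoxymethoxy)-2,3-dihydro-1H-indene-4-carbaldehyde | COCOc1ccc2CCC(O)c2c1C=O
F6 | step 12 | rac-7-(dimethoxymethyl)-6-(methoxymethoxy)-2,3-dihydro-1H-inden-1-ol | COCOc1ccc2CCC(O)c2c1C(OC)OC
F7 | step 12 | 7-(dimethoxymethyl)-6-(methoxymethoxy)-2,3-dihydro-1H-inden-1-one | COCOc1ccc2CCC(=O)c2c1C(OC)OC
F8 | step 12 | rac-7-(dimethoxymethyl)-2-(2-hydroxypropan-2-yl)-6-(methoxymethoxy)-2,3-dihydro-1H-inden-1-one | COCOc1ccc2CC(C(C)(C)O)C(=O)c2c1C(OC)OC
F9 | step 12 | 7-(dimethoxymethyl)-6-(methoxymethoxy)-2-(propan-2-ylidene)-2,3-dihydro-1H-inden-1-one | COCOc1ccc2CC(=C(C)C)C(=O)c2c1C(OC)OC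
F10 | step 12 | rac-7-(dimethoxymethyl)-6-(methoxymethoxy)-2-(propan-2-ylidene)-2,3-dihydro-1H-inden-1-ol | COCOc1ccc2CC(=C(C)C)C(O)c2c1C(OC)OC
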